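**Retrosynthetic overview**
- The target is reached by hydrogenolysis of a precursor whose ring B carries a benzyl ester and two benzyl ethers.
- The pyranone of the isocoumarin is the only ring made. It comes from enol-lactonisation of a ring-A 2-(2-oxoheptyl)benzoic acid; ring A carries a tert-butyl ester and ring B a benzyl ester, so only ring A cyclises.
- Both ArCH2–C(=O)C5H11 bonds come from one Claisen-type acylation: the doubly laterally lithiated bis(o-toluate) diaryl ether plus N-methoxy-N-methylhexanamide (key C–C step).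
- The diaryl ether C–O bond comes from an Ullmann coupling of tert-butyl 2-bromo-4-methoxy-6-methylbenzoate (from 4-methoxy-2-methylaniline) with benzyl 4,6-bis(benzyloxy)-3-hydroxy-2-methylbenzoate (from orsellinic acid).
- Order: both benzene rings are bought; ether first, side chains second, pyranone ring third, deprotection last.

Assumption: the target SMILES has no stereocentre and no stereogenic double bond, so the compound is achiral and no enantiocontrol is needed; ring B is made as the open keto acid drawn.

**Step 1**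
Reactants: 1 orsellinic acid (2,4-dihydroxy-6-methylbenzoic acid)
Product: 2 benzyl 2,4-bis(benzyloxy)-6-methylbenzoate
Conditions: BnBr (3.6 equiv), K2CO3 (4 equiv), TBAI (cat.), DMF, 60 °C
Reagents that add atoms: benzyl bromide, BrCc1ccccc1
Why: The carboxylate and both phenoxides are benzylated by SN2 (Williamson alkylation), heat and iodide catalysis driving the hydrogen-bonded 2-OH to completion.

**Step 2**
Reactants: 2 benzyl 2,4-bis(benzyloxy)-6-methylbenzoate
Product: 3 benzyl 4,6-bis(benzyloxy)-3-bromo-2-methylbenzoate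
Conditions: NBS (1.05 equiv), MeCN, 0 °C to rt, dark
Reagents that add atoms: N-bromosuccinimide, O=C1CCC(=O)N1Br
Why: Electrophilic aromatic bromination goes to the position para to one benzyloxy group and ortho to the other (next to the methyl), because the site between the two benzyloxy groups is more crowded, as in halogenation of 2,4-dialkoxy-6-methylbenzoates.

**Step 3**
Reactants: 3 benzyl 4,6-bis(benzyloxy)-3-bromo-2-methylbenzoate
Product: 4 benzyl 4,6-bis(benzyloxy)-2-methyl-3-(4,4,5,5-tetramethyl-1,3,2-dioxaborolan-2-yl)benzoate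
Conditions: B2pin2 (1.5 equiv), XPhos Pd G2 (3 mol%), KOAc (3 equiv), 1,4-dioxane, 100 °C
Reagents that add atoms: bis(pinacolato)diboron, CC1(C)OB(OC1(C)C)B1OC(C)(C)C(C)(C)O1
Why: Miyaura borylation with a bulky biarylphosphine–Pd catalyst tolerates the two ortho substituents and the esters, with KOAc enabling transmetalation without Suzuki homocoupling.

**Step 4**
Reactants: 4 benzyl 4,6-bis(benzyloxy)-2-methyl-3-(4,4,5,5-tetramethyl-1,3,2-dioxaborolan-2-yl)benzoate
Product: 5 benzyl 4,6-bis(benzyloxy)-3-hydroxy-2-methylbenzoate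
Conditions: 30% H2O2, 1 M NaOH (1.1 equiv), THF, 0 °C; 1 M HCl work-up
Reagents that add atoms: hydrogen peroxide, OO
Why: Hydroperoxide adds to boron and the aryl group migrates to oxygen (oxidative ipso-hydroxylation of an arylboronate), too mild to touch the hindered benzyl ester.

**Step 5**
Reactants: 6 4-methoxy-2-methylaniline
Product: 7 2-bromo-4-methoxy-6-methylaniline
Conditions: NBS (1.0 equiv), DMF, 0 °C
Reagents that add atoms: N-bromosuccinimide, O=C1CCC(=O)N1Br
Why: Electrophilic aromatic bromination is directed by the free NH2 to its only open ortho position (para is blocked by OMe), and one equivalent of NBS stops at monobromination.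

**Step 6**
Reactants: 7 2-bromo-4-methoxy-6-methylaniline
Product: 9 1-bromo-2-iodo-5-methoxy-3-methylbenzene, via arenediazonium hydrogensulfate 8 (not isolated)
Conditions: NaNO2, aq. H2SO4/MeCN, 0 °C; then aq. KI, 0 °C to rt
Reagents that add atoms: potassium iodide, [K+].[I-]
Why: Diazotisation followed by iodide displacement (Sandmeyer-type iodination, no copper needed) puts iodine exactly where the carboxyl carbon is wanted.

**Step 7**
Reactants: 9 1-bromo-2-iodo-5-methoxy-3-methylbenzene
Product: 11 tert-butyl 2-bromo-4-methoxy-6-methylbenzoate, via arylmagnesium chloride 10 (not isolated)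
Conditions: i-PrMgCl·LiCl (1.1 equiv), THF, −30 °C; then Boc2O (1.3 equiv), −30 °C to rt; aq. NH4Cl
Reagents that add atoms: di-tert-butyl dicarbonate, CC(C)(C)OC(=O)OC(=O)OC(C)(C)C
Why: Iodine–magnesium exchange (Knochel turbo-Grignard) is selective for C–I over C–Br at a temperature where the ortho-bromo Grignard does not form an aryne, and acylation by Boc2O gives the hindered tert-butyl ester directly.

**Step 8**
Reactants: 5 benzyl 4,6-bis(benzyloxy)-3-hydroxy-2-methylbenzoate; 11 tert-butyl 2-bromo-4-methoxy-6-methylbenzoate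
Product: 12 benzyl 4,6-bis(benzyloxy)-3-[2-(tert-butoxycarbonyl)-5-methoxy-3-methylphenoxy]-2-methylbenzoate
Conditions: CuI (10 mol%), picolinic acid (20 mol%), K3PO4 (2 equiv), DMSO, 90 °C, argon
Reagents that add atoms: none
Why: Ullmann diaryl ether coupling, where the CuI/picolinic acid system is suited to 2,6-disubstituted phenols and the bromide is activated by its ortho ester and has only one ortho substituent.

**Step 9**
Reactants: 13 hexanoyl chloride; 14 N,O-dimethylhydroxylamine hydrochloride
Product: 15 N-methoxy-N-methylhexanamide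
Conditions: Et3N (2.2 equiv), CH2Cl2, 0 °C to rt
Reagents that add atoms: none
Why: Acyl substitution of the acid chloride by the liberated hydroxylamine (Weinreb amide formation) is fast and clean with Et3N as HCl scavenger.

**Step 10**
Reactants: 12 benzyl 4,6-bis(benzyloxy)-3-[2-(tert-butoxycarbonyl)-5-methoxy-3-methylphenoxy]-2-methylbenzoate; 15 N-methoxy-N-methylhexanamide
Product: 18 benzyl 4,6-bis(benzyloxy)-3-[2-(tert-butoxycarbonyl)-5-methoxy-3-(2-oxoheptyl)phenoxy]-2-(2-oxoheptyl)benzoate, via dilithiated bis-toluate 16 (not isolated), via bis-hemiaminal dilithium alkoxide 17 (not isolated)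
Conditions: LDA (commercial, 2.5 equiv), THF, −78 °C, 45 min; 15 (3 equiv), −78 to −40 °C; AcOH, −78 °C
Reagents that add atoms: none
Why: Claisen-type condensation in which LDA removes one proton from each ester-activated methyl (lateral lithiation) and each benzylic anion acylates a Weinreb amide whose chelated tetrahedral adduct prevents over-addition; the bulky tert-butyl ester blocks intramolecular attack and the lithiated ring A is too electron-rich for a Truce–Smiles aryl shift.

**Step 11**
Reactants: 18 benzyl 4,6-bis(benzyloxy)-3-[2-(tert-butoxycarbonyl)-5-methoxy-3-(2-oxoheptyl)phenoxy]-2-(2-oxoheptyl)benzoate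
Product: 20 benzyl 4,6-bis(benzyloxy)-3-[(6-methoxy-1-oxo-3-pentyl-1H-isochromen-8-yl)oxy]-2-(2-oxoheptyl)benzoate, via ring-A keto acid 19 (not isolated)
Conditions: TFA/CH2Cl2 (1:4), 0 °C to rt; evaporate; TFAA (1.5 equiv), CH2Cl2, 0 °C
Reagents that add atoms: none
Why: TFA cleaves only the tert-butyl ester (E1 loss of isobutene) and the freed 2-(2-oxoheptyl)benzoic acid undergoes TFAA-driven enol-lactonisation to the isocoumarin, whereas ring B has no free acid to cyclise and no free position ortho to the ether oxygen for xanthone formation.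

**Step 12**
Reactants: 20 benzyl 4,6-bis(benzyloxy)-3-[(6-methoxy-1-oxo-3-pentyl-1H-isochromen-8-yl)oxy]-2-(2-oxoheptyl)benzoate
Product: 21 beta-collatolic acid, 4,6-dihydroxy-3-[(6-methoxy-1-oxo-3-pentyl-1H-isochromen-8-yl)oxy]-2-(2-oxoheptyl)benzoic acid
Conditions: H2 (1 atm), 10% Pd/C, EtOAc, rt, stopped after uptake of 3 equiv H2
Reagents that add atoms: none
Why: Pd-catalysed hydrogenolysis removes the two benzyl ethers and the benzyl ester faster than the conjugated trisubstituted enol-lactone alkene or the ketone is reduced, and the neutral medium avoids dehydration of the ring-B keto acid.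

**Compound list**
1 | orsellinic acid (2,4-dihydroxy-6-methylbenzoic acid) | Cc1cc(O)cc(O)c1C(=O)O | starting material
2 | benzyl 2,4-bis(benzyloxy)-6-methylbenzoate | Cc1cc(OCc2ccccc2)cc(OCc2ccccc2)c1C(=O)OCc1ccccc1 | intermediate
3 | benzyl 4,6-bis(benzyloxy)-3-bromo-2-methylbenzoate | Cc1c(Br)c(OCc2ccccc2)cc(OCc2ccccc2)c1C(=O)OCc1ccccc1 | intermediate
4 | benzyl 4,6-bis(benzyloxy)-2-methyl-3-(4,4,5,5-tetramethyl-1,3,2-dioxaborolan-2-yl)benzoate | Cc1c(B2OC(C)(C)C(C)(C)O2)c(OCc2ccccc2)cc(OCc2ccccc2)c1C(=O)OCc1ccccc1 | intermediate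
5 | benzyl 4,6-bis(benzyloxy)-3-hydroxy-2-methylbenzoate | Cc1c(O)c(OCc2ccccc2)cc(OCc2ccccc2)c1C(=O)OCc1ccccc1 | intermediate
6 | 4-methoxy-2-methylaniline | COc1ccc(N)c(C)c1 | starting material
7 | 2-bromo-4-methoxy-6-methylaniline | COc1cc(C)c(N)c(Br)c1 | intermediate
8 | 2-bromo-4-methoxy-6-methylbenzenediazonium hydrogensulfate | COc1cc(C)c([N+]#N)c(Br)c1.OS(=O)(=O)[O-] | intermediate (not isolated)
9 | 1-bromo-2-iodo-5-methoxy-3-methylbenzene | COc1cc(C)c(I)c(Br)c1 | intermediate
10 | (2-bromo-4-methoxy-6-methylphenyl)magnesium chloride | COc1cc(C)c([Mg]Cl)c(Br)c1 | intermediate (not isolated)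
11 | tert-butyl 2-bromo-4-methoxy-6-methylbenzoate | COc1cc(C)c(C(=O)OC(C)(C)C)c(Br)c1 | intermediate
12 | benzyl 4,6-bis(benzyloxy)-3-[2-(tert-butoxycarbonyl)-5-methoxy-3-methylphenoxy]-2-methylbenzoate | Cc1c(Oc2cc(OC)cc(C)c2C(=O)OC(C)(C)C)c(OCc2ccccc2)cc(OCc2ccccc2)c1C(=O)OCc1ccccc1 | intermediate
13 | hexanoyl chloride | CCCCCC(=O)Cl | starting material
14 | N,O-dimethylhydroxylamine hydrochloride | CNOC.Cl | starting material
15 | N-methoxy-N-methylhexanamide | CCCCCC(=O)N(C)OC | intermediate
16 | benzyl 4,6-bis(benzyloxy)-3-[2-(tert-butoxycarbonyl)-3-(lithiomethyl)-5-methoxyphenoxy]-2-(lithiomethyl)benzoate | [Li]Cc1c(Oc2cc(OC)cc(C[Li])c2C(=O)OC(C)(C)C)c(OCc2ccccc2)cc(OCc2ccccc2)c1C(=O)OCc1ccccc1 | intermediate (not isolated)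
17 | dilithium bis-alkoxide of the double Weinreb adduct of 16 (each new chain is CH2–C(OLi)(NMeOMe)C5H11; both hemiaminal carbons unspecified, lost on quench) | CCCCCC(O[Li])(N(C)OC)Cc1c(Oc2cc(OC)cc(CC(O[Li])(CCCCC)N(C)OC)c2C(=O)OC(C)(C)C)c(OCc2ccccc2)cc(OCc2ccccc2)c1C(=O)OCc1ccccc1 | intermediate (not isolated)
18 | benzyl 4,6-bis(benzyloxy)-3-[2-(tert-butoxycarbonyl)-5-methoxy-3-(2-oxoheptyl)phenoxy]-2-(2-oxoheptyl)benzoate | CCCCCC(=O)Cc1c(Oc2cc(OC)cc(CC(=O)CCCCC)c2C(=O)OC(C)(C)C)c(OCc2ccccc2)cc(OCc2ccccc2)c1C(=O)OCc1ccccc1 | intermediate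
19 | 2-{4,6-bis(benzyloxy)-3-[(benzyloxy)carbonyl]-2-(2-oxoheptyl)phenoxy}-4-methoxy-6-(2-oxoheptyl)benzoic acid | CCCCCC(=O)Cc1c(Oc2cc(OC)cc(CC(=O)CCCCC)c2C(=O)O)c(OCc2ccccc2)cc(OCc2ccccc2)c1C(=O)OCc1ccccc1 | intermediate (not isolated)
20 | benzyl 4,6-bis(benzyloxy)-3-[(6-methoxy-1-oxo-3-pentyl-1H-isochromen-8-yl)oxy]-2-(2-oxoheptyl)benzoate | CCCCCC(=O)Cc1c(Oc2cc(OC)cc3cc(CCCCC)oc(=O)c23)c(OCc2ccccc2)cc(OCc2ccccc2)c1C(=O)OCc1ccccc1 | intermediate
21 | beta-collatolic acid, 4,6-dihydroxy-3-[(6-methoxy-1-oxo-3-pentyl-1H-isochromen-8-yl)oxy]-2-(2-oxoheptyl)benzoic acid (achiral) | CCCCCC(=O)Cc1c(Oc2cc(OC)cc3cc(CCCCC)oc(=O)c23)c(O)cc(O)c1C(=O)O | target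

**Totals**
Total step count: 12. Longest linear sequence: 8 steps (steps 1, 2, 3, 4, 8, 10, 11, 12).

**Three steps most likely to fail, with fallbacks**

Step 8 (Ullmann coupling of a 2,6-disubstituted phenol with a bromide next to a bulky ester). The fallback sets out from 9 and comes back at 12. Iodide 9 is exchanged as before to Grignard 10, which is quenched with CO2 instead of Boc2O to give 2-bromo-4-methoxy-6-methylbenzoic acid F1. Its free ortho-carboxylate is a far stronger accelerating group for copper-mediated aryl ether formation than an ester. Under classical Ullmann–Goldberg conditions (Cu powder/CuI, K2CO3, DMF with a little pyridine, 110 °C) F1 is coupled with phenol 5 to give 2-{4,6-bis(benzyloxy)-3-[(benzyloxy)carbonyl]-2-methylphenoxy}-4-methoxy-6-methylbenzoic acid F2. The hindered acid is then tert-butylated under neutral conditions with N,N-dimethylformamide di-tert-butyl acetal in toluene at 80 °C, which gives 12.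

Step 10 (double lateral lithiation and double acylation; the main risks are enolisation of the Weinreb amide by the benzylic anions and incomplete second acylation). The fallback sets out from 12 and comes back at 18. Dianion 16 is made in the same way but trapped with hexanal, which adds much faster than it enolises (aldol-type addition, −78 °C). The mixture is quenched cold with AcOH before the alkoxides can lactonise onto the esters. This gives the diol benzyl 4,6-bis(benzyloxy)-3-[2-(tert-butoxycarbonyl)-3-(2-hydroxyheptyl)-5-methoxyphenoxy]-2-(2-hydroxyheptyl)benzoate F3 as a diastereomer mixture, which does not matter because both carbinol centres are removed next. Oxidation with Dess–Martin periodinane (NaHCO3, CH2Cl2, rt) converts F3 into bis-ketone 18.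

Step 12 (hydrogenolysis may begin to saturate the C3=C4 bond of the isocoumarin). The fallback sets out from 20 and comes back at 21 and makes no new compound F0. The three benzyl groups are removed without any reductant by Lewis-acid debenzylation with BCl3 (6 equiv) and pentamethylbenzene as benzyl-cation scavenger in CH2Cl2 at −78 to −40 °C, followed by aqueous work-up. Under these conditions the alkene cannot be reduced, and the non-chelated ring-A methyl ether and the diaryl ether are not cleaved at this temperature.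

**Further compounds**
F1 | step 8 | 2-bromo-4-methoxy-6-methylbenzoic acid | COc1cc(C)c(C(=O)O)c(Br)c1
F2 | step 8 | 2-{4,6-bis(benzyloxy)-3-[(benzyloxy)carbonyl]-2-methylphenoxy}-4-methoxy-6-methylbenzoic acid | Cc1c(Oc2cc(OC)cc(C)c2C(=O)O)c(OCc2ccccc2)cc(OCc2ccccc2)c1C(=O)OCc1ccccc1
F3 | step 10 | benzyl 4,6-bis(benzyloxy)-3-[2-(tert-butoxycarbonyl)-3-(2-hydroxyheptyl)-5-methoxyphenoxy]-2-(2-hydroxyheptyl)benzoate (carbinol centres unspecified) | CCCCCC(O)Cc1c(Oc2cc(OC)cc(CC(O)CCCCC)c2C(=O)OC(C)(C)C)c(OCc2ccccc2)cc(OCc2ccccc2)c1C(=O)OCc1ccccc1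
F0 | step 12 | none | none
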